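**Remark on the chemistry (numbering).** The target is numbered as a spiro[5.5]undecane. Ring A is C1–C6: C1 carries the exocyclic CH2, C2 the hydroxyl, C3=C4 the vinyl bromide, C5 the two methyl groups. Ring B is C6–C11: C9 carries CH3 and Cl, C10 carries Br. With these locants the SMILES reads (2R,6S,9S,10S). The same locants are used for all intermediates, open-chain ones included.

## Analysis of the target

The compound is a chamigrene-type spiro[5.5]undecane in which the spiro carbon C6 is quaternary and is bonded to a second quaternary carbon, C5 (CMe2), so the C5–C6 bond is the most congested one in the molecule. Ring A also carries an exocyclic methylene (C1), a secondary, doubly allylic alcohol (C2, R) and a vinyl bromide (C3=C4–Br). Ring B carries a tertiary chloride (C9, S) next to a secondary bromide (C10, S). In the chair of ring B that keeps C5 equatorial, Br and Cl are trans and both equatorial, with Br cis to C5 and Cl cis to C1. That arrangement is the opposite of what trans-diaxial (Fürst–Plattner) addition of Br/Cl to a C9=C10 alkene of the finished spirocycle would give. The triad C6/C9/C10 of ring B is therefore the feature that decides the strategy: the halogens have to be in place before ring B exists, and ring B has to be closed at the C6–C11 bond. The C2 carbinol sits in a pocket that is almost symmetric with respect to the two ring B methylenes on C6, so it needs reagent control. Sensitive groups are the tertiary chloride (ionisation, E1), the bromide β to it (base), the doubly allylic alcohol (ionisation), the vinyl bromide (low-valent metals) and the skipped and exocyclic alkenes (acid isomerisation).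

## Retrosynthetic reasoning

**19 to 18.** The C2–O bond and the exocyclic alkene are traced back to a C1–C2 epoxide. Opening 18 at the tertiary C1–O bond with loss of a methyl proton leaves the C2–O bond untouched, so C2 is set in the epoxide. The forward reaction has to abstract a proton only from the C1 methyl group; C6 is quaternary and offers none.

**18 to 17.** The epoxide oxygen is removed to give the conjugated bromodiene 17. Of its two alkenes only C1=C2 is electron-rich, and a chiral ketone-catalysed (Shi) epoxidation can choose the face by reagent control, which the substrate itself cannot do.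

**17 to 15 (key disconnection).** The C6–C11 bond is cut, which opens ring B and leaves a monocyclic cyclohexadiene carrying an open-chain primary alcohol with the C9–Cl and C10–Br stereocentres already in place. This cut is chosen because ring closure through a chair then relays the two acyclic stereocentres to C6, and because the quaternary C5 is already attached to C6, so the congested bond never has to be made between two fully substituted carbons. The forward step has to ionise only at C11, attack through C6 of the tetrasubstituted C6=C1 alkene, and end by loss of a proton.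

**15 to 14.** Both carbon–halogen bonds are cut together. A (Z)-allylic alcohol is the substrate of a titanium-mediated enantioselective bromochlorination that puts Br on the carbon next to the carbinol and Cl on the tertiary carbon, anti. The (Z) geometry is what translates into the trans relationship on ring B.

**14 to 11 (via 13 and 12).** The vinyl bromide goes back to a ketone at C4 through its enol triflate. C5 is quaternary, so the ketone can enolise only towards C3 and the bromide position is unambiguous. These base-mediated steps are placed before the halogens of ring B are introduced.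

**11 to 10.** The second methyl group on C5 is removed. Deconjugative α-methylation of enone 10 creates the quaternary C5 and at the same time moves the alkene to C6=C1, which is exactly the nucleophilic alkene the key step needs.

**10 to 5 and 7.** The C6–C7 bond is cut by a Stork–Danheiser disconnection: a homoallylic organolithium from iodide 5 adds to the carbonyl of vinylogous ester 7, and hydrolysis transposes the carbonyl to C4.

**5 to 1 and 7 to 6.** Iodide 5 comes from the commercial (Z)-enynol 1 by silylation, semihydrogenation and hydroboration–iodination; the (Z) alkene is bought, not made. Vinylogous ester 7 is the α′-methylation product of commercial 6.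

## Alternatives that were turned down

**Alternative 1:** the textbook Diels–Alder disconnection of ring B (bonds C6–C11 and C7–C8). An exocyclic enone of ring A such as A1 would react with a methyl-substituted C5 diene to give the spiro ketone A2 with a C9=C10 alkene. It was turned down for three reasons. A1 is a hindered α,α-disubstituted dienophile, for which enantioselective catalysis is not secure. Bromochlorination of A2-type alkenes goes by trans-diaxial opening from the half-chair with C5 equatorial, which puts Br syn to C1 and Cl syn to C5, the C9,C10 bis-epimer of the target. Ring A arrives with a ketone at C1 that must be methylenated next to the spiro centre, and with C2–C4 unfunctionalised.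

**Alternative 2:** set C6 by a palladium-catalysed enantioselective decarboxylative allylation to give ketone A3, then close ring B by ring-closing metathesis (second-generation Grubbs catalyst) to A4. C6 would be set well, but the route ends at the same C9=C10 alkene as Alternative 1 and meets the same mismatch in the halogenation. It also leaves the C1 carbonyl, the C2 oxygen and the C3=C4–Br unit to be installed one by one on a ring with no handle at C4.

**Alternative 3:** the reverse order, ring A last. A cyclohexylidene allylsilane on a pre-halogenated ring B (A5) would be ionised to a 2-bromoallyl cation at C5, which attacks C6 and closes ring A with the vinyl bromide and exocyclic methylene in place. It was turned down because C6 is trigonal while the new bond forms, and the ring B chair then prefers both halogens axial (methyl equatorial). Equatorial attack on that chair places C5 anti to Br, the wrong C6 epimer. In addition the doubly allylic C2–O bond of A5 would ionise in competition, and A5 needs a β-bromo cyclohexanone, which eliminates HBr easily.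

Key step: step 11

## Route

Step 1
Reactants: 1 (Z)-3-methylpent-2-en-4-yn-1-ol
Product: 2 (Z)-triisopropyl[(3-methylpent-2-en-4-yn-1-yl)oxy]silane
Conditions: i-Pr3SiCl, imidazole, DMF, 0 °C to rt
Reagents that add atoms: chlorotriisopropylsilane, CC(C)[Si](Cl)(C(C)C)C(C)C
Why: Standard silylation of a primary alcohol. The triisopropylsilyl ether should survive organolithium, dilute acid, KOt-Bu and KN(SiMe3)2, and has no arene that could bind the ruthenium catalyst of step 8.

Step 2
Reactants: 2 (Z)-triisopropyl[(3-methylpent-2-en-4-yn-1-yl)oxy]silane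
Product: 3 (Z)-triisopropyl[(3-methylpenta-2,4-dien-1-yl)oxy]silane
Conditions: H2 (1 atm), Pd/CaCO3–Pb(OAc)2 (Lindlar catalyst), quinoline, hexane, rt
Reagents that add atoms: none
Why: Lindlar semihydrogenation of the terminal alkyne of a conjugated enyne; the trisubstituted (Z) alkene is not touched.

Step 3
Reactants: 3 (Z)-triisopropyl[(3-methylpenta-2,4-dien-1-yl)oxy]silane
Product: 5 (Z)-[(5-iodo-3-methylpent-2-en-1-yl)oxy]triisopropylsilane, via B-alkyl-9-BBN adduct 4 (not isolated)
Conditions: 9-BBN, THF, 0 °C to rt; then NaOMe, I2, MeOH–THF, 0 °C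
Reagents that add atoms: iodine, II
Why: Anti-Markovnikov hydroboration of the monosubstituted vinyl group of the diene, then base-induced iodinolysis of the primary B–C bond. The trisubstituted alkene is too hindered for 9-BBN.

Step 4
Reactants: 6 3-ethoxy-2-methylcyclohex-2-en-1-one
Product: 7 3-ethoxy-2,6-dimethylcyclohex-2-en-1-one (racemic)
Conditions: LiN(i-Pr)2, THF, −78 °C; MeI, −78 to 0 °C
Reagents that add atoms: iodomethane, CI
Why: Kinetic α′-enolate alkylation of a vinylogous ester. The new stereocentre becomes C1 and is erased in step 6, so the racemate is used.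

Step 5
Reactants: 5 (Z)-[(5-iodo-3-methylpent-2-en-1-yl)oxy]triisopropylsilane; 7 3-ethoxy-2,6-dimethylcyclohex-2-en-1-one
Product: 10 2,4-dimethyl-3-[(3Z)-3-methyl-5-(triisopropylsilyloxy)pent-3-en-1-yl]cyclohex-2-en-1-one (racemic), via homoallyllithium reagent 8 (not isolated), via tertiary allylic alkoxide 9 (not isolated)
Conditions: t-BuLi (2.1 equiv), Et2O–pentane, −78 °C; add 7, −78 to 0 °C; then 1 M HCl, THF, rt
Reagents that add atoms: water, O
Why: Stork–Danheiser sequence: iodine–lithium exchange, 1,2-addition to the vinylogous ester carbonyl (forms C6–C7), then acid hydrolysis with carbonyl transposition to C4.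

Step 6
Reactants: 10 2,4-dimethyl-3-[(3Z)-3-methyl-5-(triisopropylsilyloxy)pent-3-en-1-yl]cyclohex-2-en-1-one
Product: 11 2,2,4-trimethyl-3-[(3Z)-3-methyl-5-(triisopropylsilyloxy)pent-3-en-1-yl]cyclohex-3-en-1-one
Conditions: KOt-Bu (1.1 equiv), t-BuOH–THF, 0 °C; MeI, 0 °C to rt
Reagents that add atoms: iodomethane, CI
Why: Deconjugative α-alkylation through the thermodynamic, fully substituted homoannular dienolate. Methylation at C5 makes the quaternary carbon and leaves the alkene at C6=C1; the compound becomes achiral.

Step 7
Reactants: 11 2,2,4-trimethyl-3-[(3Z)-3-methyl-5-(triisopropylsilyloxy)pent-3-en-1-yl]cyclohex-3-en-1-one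
Product: 12 4,6,6-trimethyl-5-[(3Z)-3-methyl-5-(triisopropylsilyloxy)pent-3-en-1-yl]cyclohexa-1,4-dien-1-yl trifluoromethanesulfonate
Conditions: KN(SiMe3)2, THF, −78 °C; PhNTf2, −78 to 0 °C
Reagents that add atoms: N-phenylbis(trifluoromethanesulfonimide), O=S(=O)(N(c1ccccc1)S(=O)(=O)C(F)(F)F)C(F)(F)F
Why: Enolate O-triflation. The ketone has α-hydrogens only at C3 because C5 is quaternary, so a single enol triflate can form.

Step 8
Reactants: 12 4,6,6-trimethyl-5-[(3Z)-3-methyl-5-(triisopropylsilyloxy)pent-3-en-1-yl]cyclohexa-1,4-dien-1-yl trifluoromethanesulfonate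
Product: 13 {[(2Z)-5-(5-bromo-2,6,6-trimethylcyclohexa-1,4-dien-1-yl)-3-methylpent-2-en-1-yl]oxy}triisopropylsilane
Conditions: LiBr, [Cp*Ru(MeCN)3]OTf (5 mol %), 1,3-dimethyl-2-imidazolidinone, rt to 40 °C
Reagents that add atoms: lithium bromide, [Li+].[Br-]
Why: Catalytic triflate-to-bromide exchange of alkenyl triflates by a cationic divalent ruthenium complex. It runs without base and with retention of the alkene position.

Step 9
Reactants: 13 {[(2Z)-5-(5-bromo-2,6,6-trimethylcyclohexa-1,4-dien-1-yl)-3-methylpent-2-en-1-yl]oxy}triisopropylsilane
Product: 14 (2Z)-5-(5-bromo-2,6,6-trimethylcyclohexa-1,4-dien-1-yl)-3-methylpent-2-en-1-ol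
Conditions: Bu4NF, THF, 0 °C to rt
Reagents that add atoms: none
Why: Fluoride cleavage of the silyl ether frees the allylic alcohol that directs the next step.

Step 10
Reactants: 14 (2Z)-5-(5-bromo-2,6,6-trimethylcyclohexa-1,4-dien-1-yl)-3-methylpent-2-en-1-ol
Product: 15 (2S,3S)-2-bromo-5-(5-bromo-2,6,6-trimethylcyclohexa-1,4-dien-1-yl)-3-chloro-3-methylpentan-1-ol
Conditions: N-bromosuccinimide, ClTi(Oi-Pr)3, chiral tridentate Schiff-base ligand (salicylaldimine of an enantiopure 2-amino-1,1-diarylalkanol, 20 mol %), hexanes, −20 °C
Reagents that add atoms: N-bromosuccinimide, O=C1CCC(=O)N1Br; chlorotitanium triisopropoxide, CC(C)O[Ti](Cl)(OC(C)C)OC(C)C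
Why: Titanium-mediated enantioselective bromochlorination of allylic alcohols: Br goes to the carbon next to the carbinol (C10) and Cl anti to the tertiary carbon (C9), so the (Z) alkene gives the relative configuration that is trans on ring B, and the ligand enantiomer is chosen for (2S,3S). Both halogens are delivered from titanium bound to the allylic alkoxide, which is why isolated alkenes are left alone in this reaction class; the tetrasubstituted ring alkene is also shielded by the neighbouring quaternary carbon.

Step 11
Reactants: 15 (2S,3S)-2-bromo-5-(5-bromo-2,6,6-trimethylcyclohexa-1,4-dien-1-yl)-3-chloro-3-methylpentan-1-ol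
Product: 17 (6S,9S,10S)-4,10-dibromo-9-chloro-1,5,5,9-tetramethylspiro[5.5]undeca-1,3-diene, via primary triflate 16 (not isolated)
Conditions: Tf2O, 2,6-di-tert-butyl-4-methylpyridine, CH2Cl2, −78 °C; then (CF3)2CHOH, −78 to −20 °C
Reagents that add atoms: none
Why: O-Triflation gives 16; in the ionising, non-nucleophilic fluoro alcohol the primary triflate leaves, either with bridging by the C10 bromine (bromiranium ion across C10–C11) or by direct displacement, and C6 of the tetrasubstituted C6=C1 alkene attacks C11, after which the tertiary C1 cation loses the doubly allylic C2 proton to the hindered pyridine to give the conjugated bromodiene. The closest known reaction types are the solvolytic cation–olefin (π-participation) cyclisation of alkenyl sulfonates and the enantiospecific cyclisations relayed by bromiranium ions generated from β-bromo leaving-group precursors in fluoro alcohols. Ring B closes as a six-membered ring through a chair, by attack on the primary carbon C11; with respect to the bromiranium ion this is opening at its less substituted end. C6 is set by that chair: Br is equatorial (anti to the forming C6–C11 bond, enforced on the bromiranium path and favoured on the direct path because an axial Br would clash with the axial C1), Cl is then equatorial and the C9 methyl axial, and the quaternary C5 takes the equatorial position while trigonal C1 goes axial, which places C5 cis to Br, that is (6S). C9 and C10 are not touched, since the C10–Br bond is never broken for good and C9 is not involved. The step needs attack at C11 and not at C10 (which would give a cyclopentane): C10 is neopentyl-like, flanked by the fully substituted C9, and inductively deactivated by the C9 chlorine. It also needs the C9–Cl bond to stay intact, which the low temperature and the far better triflate leaving group should secure, and it needs proton loss from C2 and not from the methyl group, which the doubly allylic C2–H favours.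

Step 12
Reactants: 17 (6S,9S,10S)-4,10-dibromo-9-chloro-1,5,5,9-tetramethylspiro[5.5]undeca-1,3-diene
Product: 18 (1S,2R,6R,9S,10S)-4,10-dibromo-9-chloro-1,2-epoxy-1,5,5,9-tetramethylspiro[5.5]undec-3-ene
Conditions: D-fructose-derived Shi ketone (30 mol %), KHSO5 (as Oxone), K2CO3, Bu4NHSO4, MeCN–dimethoxymethane / aq. Na2B4O7–Na2EDTA buffer, 0 °C
Reagents that add atoms: potassium peroxymonosulfate, [K+].[O-]S(=O)(=O)OO
Why: Shi epoxidation by a chiral dioxirane: only the electron-rich trisubstituted C1=C2 alkene reacts, the bromo-substituted alkene is deactivated. The face is chosen by the catalyst through its spiro transition state (the same sense as for 1-substituted cyclohexenes), which should give the (2R) oxygen that the substrate cannot direct.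

Step 13
Reactants: 18 (1S,2R,6R,9S,10S)-4,10-dibromo-9-chloro-1,2-epoxy-1,5,5,9-tetramethylspiro[5.5]undec-3-ene
Product: 19 (2R,6S,9S,10S)-4,10-dibromo-9-chloro-5,5,9-trimethyl-1-methylidenespiro[5.5]undec-3-en-2-ol
Conditions: Et2Al(2,2,6,6-tetramethylpiperidide) (from LiTMP and Et2AlCl), toluene, 0 °C; aq. Rochelle salt
Reagents that add atoms: none
Why: Aluminium amide isomerisation of a trisubstituted epoxide to an allylic alcohol by syn-elimination within the O–Al complex. The only β-hydrogens on the C1 side are those of the methyl group (C6 is quaternary), so the exocyclic alkene forms; the C2–O bond is not broken, so C2 stays (R).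

## Compound list

1 | (Z)-3-methylpent-2-en-4-yn-1-ol | OC/C=C(C)\C#C | starting material
2 | (Z)-triisopropyl[(3-methylpent-2-en-4-yn-1-yl)oxy]silane | CC(C)[Si](OC/C=C(C)\C#C)(C(C)C)C(C)C | intermediate
3 | (Z)-triisopropyl[(3-methylpenta-2,4-dien-1-yl)oxy]silane | CC(C)[Si](OC/C=C(C)\C=C)(C(C)C)C(C)C | intermediate
4 | 9-[(3Z)-3-methyl-5-(triisopropylsilyloxy)pent-3-en-1-yl]-9-borabicyclo[3.3.1]nonane | CC(C)[Si](OC/C=C(C)\CCB1C2CCCC1CCC2)(C(C)C)C(C)C | intermediate
5 | (Z)-[(5-iodo-3-methylpent-2-en-1-yl)oxy]triisopropylsilane | CC(C)[Si](OC/C=C(C)\CCI)(C(C)C)C(C)C | intermediate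
6 | 3-ethoxy-2-methylcyclohex-2-en-1-one | CCOC1=C(C)C(=O)CCC1 | starting material
7 | 3-ethoxy-2,6-dimethylcyclohex-2-en-1-one (racemic) | CCOC1=C(C)C(=O)C(C)CC1 | intermediate
8 | [(3Z)-3-methyl-5-(triisopropylsilyloxy)pent-3-en-1-yl]lithium | [Li]CC/C(C)=C\CO[Si](C(C)C)(C(C)C)C(C)C | intermediate
9 | 3-ethoxy-2,6-dimethyl-1-[(3Z)-3-methyl-5-(triisopropylsilyloxy)pent-3-en-1-yl]cyclohex-2-en-1-ol (as its lithium alkoxide, diastereomer mixture) | CCOC1=C(C)C(O)(CC/C(C)=C\CO[Si](C(C)C)(C(C)C)C(C)C)C(C)CC1 | intermediate
10 | 2,4-dimethyl-3-[(3Z)-3-methyl-5-(triisopropylsilyloxy)pent-3-en-1-yl]cyclohex-2-en-1-one (racemic) | CC1CCC(=O)C(C)=C1CC/C(C)=C\CO[Si](C(C)C)(C(C)C)C(C)C | intermediate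
11 | 2,2,4-trimethyl-3-[(3Z)-3-methyl-5-(triisopropylsilyloxy)pent-3-en-1-yl]cyclohex-3-en-1-one | CC1=C(CC/C(C)=C\CO[Si](C(C)C)(C(C)C)C(C)C)C(C)(C)C(=O)CC1 | intermediate
12 | 4,6,6-trimethyl-5-[(3Z)-3-methyl-5-(triisopropylsilyloxy)pent-3-en-1-yl]cyclohexa-1,4-dien-1-yl trifluoromethanesulfonate | CC1=C(CC/C(C)=C\CO[Si](C(C)C)(C(C)C)C(C)C)C(C)(C)C(OS(=O)(=O)C(F)(F)F)=CC1 | intermediate
13 | {[(2Z)-5-(5-bromo-2,6,6-trimethylcyclohexa-1,4-dien-1-yl)-3-methylpent-2-en-1-yl]oxy}triisopropylsilane | CC1=C(CC/C(C)=C\CO[Si](C(C)C)(C(C)C)C(C)C)C(C)(C)C(Br)=CC1 | intermediate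
14 | (2Z)-5-(5-bromo-2,6,6-trimethylcyclohexa-1,4-dien-1-yl)-3-methylpent-2-en-1-ol | CC1=C(CC/C(C)=C\CO)C(C)(C)C(Br)=CC1 | intermediate
15 | (2S,3S)-2-bromo-5-(5-bromo-2,6,6-trimethylcyclohexa-1,4-dien-1-yl)-3-chloro-3-methylpentan-1-ol | CC1=C(CC[C@](C)(Cl)[C@@H](Br)CO)C(C)(C)C(Br)=CC1 | intermediate
16 | (2S,3S)-2-bromo-5-(5-bromo-2,6,6-trimethylcyclohexa-1,4-dien-1-yl)-3-chloro-3-methylpentyl trifluoromethanesulfonate | CC1=C(CC[C@](C)(Cl)[C@@H](Br)COS(=O)(=O)C(F)(F)F)C(C)(C)C(Br)=CC1 | intermediate
17 | (6S,9S,10S)-4,10-dibromo-9-chloro-1,5,5,9-tetramethylspiro[5.5]undeca-1,3-diene | CC1=CC=C(Br)C(C)(C)[C@]12CC[C@](C)(Cl)[C@@H](Br)C2 | intermediate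
18 | (1S,2R,6R,9S,10S)-4,10-dibromo-9-chloro-1,2-epoxy-1,5,5,9-tetramethylspiro[5.5]undec-3-ene | C[C@@]12O[C@@H]1C=C(Br)C(C)(C)[C@]23CC[C@](C)(Cl)[C@@H](Br)C3 | intermediate
19 | (2R,6S,9S,10S)-4,10-dibromo-9-chloro-5,5,9-trimethyl-1-methylidenespiro[5.5]undec-3-en-2-ol | C=C1[C@H](O)C=C(Br)C(C)(C)[C@]12CC[C@](C)(Cl)[C@@H](Br)C2 | target

## Step count and least certain steps

Total step count: 13. Longest linear sequence: 12 steps (steps 1–3 and 5–13; step 4 is the one-step side branch).

**Step 11 (key step).** The least controllable events are those of the cationic intermediates. The tertiary C1 cation may lose a proton from the methyl group instead of from C2, and the skipped diene may migrate in the acidic medium before it cyclises. Opening of the bromiranium ion at C10 or ionisation at C9–Cl are further escape routes, held back by the neopentyl, chlorine-deactivated nature of C10 and by the low temperature. The fallback changes the endgame and not the ring closure. It sets out from 15 and uses the product of methyl deprotonation, (6S,9S,10S)-4,10-dibromo-9-chloro-5,5,9-trimethyl-1-methylidenespiro[5.5]undec-3-ene F1, as it is. F1 is oxidised at the doubly allylic C2 with SeO2/t-BuOOH (ene reaction, then 2,3-shift, which keeps the exocyclic alkene) to a mixture of 19 and its C2 epimer F2. The mixture is oxidised with Dess–Martin periodinane to the cross-conjugated dienone F3. F3 is reduced with the (S)-methyl CBS oxazaborolidine and catecholborane, in which the α-branched C1 flank acts as the large group, and the route comes back at 19.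

**Step 6.** Proton abstraction may take place at the side-chain CH2 (C7) instead of at ring C1–H, which after methylation would leave an exocyclic alkene; a second methylation at C3 is also possible. The fallback makes the tetrasubstituted alkene by cross-coupling instead of by enolate chemistry. It sets out from 3 (as its 9-BBN adduct 4) and from commercial 2,2-dimethylcyclohexane-1,3-dione F4. F4 is converted into its mono-ketal 6,6-dimethyl-1,4-dioxaspiro[4.5]decan-7-one F5 (ethylene glycol, TsOH). The remaining ketone, which can enolise in one direction only, is methylated (LiN(i-Pr)2, MeI) to 6,6,8-trimethyl-1,4-dioxaspiro[4.5]decan-7-one F6, and this is converted into the enol triflate F7 (KN(SiMe3)2, PhNTf2). A B-alkyl Suzuki–Miyaura coupling of F7 with 4 (PdCl2(dppf), AsPh3, Cs2CO3, DMF–THF–H2O) gives the ketal F8, and mild aqueous acid removes the ketal to come back at 11.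

**Step 8.** Exchange at the hindered enol triflate next to the quaternary carbon may be slow, and a metal hydride formed on the way may move the 1,4-diene into conjugation. The fallback goes through boron instead of direct exchange. It sets out from 12: Miyaura borylation (B2pin2, PdCl2(PPh3)2, PPh3, KOPh, toluene) gives the alkenyl boronate F9, and bromodeboronation with CuBr2 in aqueous methanol comes back at 13.

**Step 13.** The vinyl epoxide may open at the allylic C2–O bond instead of at C1–O, and the aluminium amide may dehydrohalogenate ring B. The fallback replaces the base-induced syn-elimination by a Lewis-acid-induced opening through the tertiary C1 cation. It sets out from 18: Me3SiOTf and 2,6-lutidine in toluene at −78 °C, then DBU, give the allylic silyl ether F10, and K2CO3 in methanol at 0 °C removes the silyl group to come back at 19.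

## Further compounds

F1 | step 11 | (6S,9S,10S)-4,10-dibromo-9-chloro-5,5,9-trimethyl-1-methylidenespiro[5.5]undec-3-ene | C=C1CC=C(Br)C(C)(C)[C@]12CC[C@](C)(Cl)[C@@H](Br)C2
F2 | step 11 | (2S,6S,9S,10S)-4,10-dibromo-9-chloro-5,5,9-trimethyl-1-methylidenespiro[5.5]undec-3-en-2-ol | C=C1[C@@H](O)C=C(Br)C(C)(C)[C@]12CC[C@](C)(Cl)[C@@H](Br)C2
F3 | step 11 | (6S,9S,10S)-4,10-dibromo-9-chloro-5,5,9-trimethyl-1-methylidenespiro[5.5]undec-3-en-2-one | C=C1C(=O)C=C(Br)C(C)(C)[C@]12CC[C@](C)(Cl)[C@@H](Br)C2
F4 | step 6 | 2,2-dimethylcyclohexane-1,3-dione | CC1(C)C(=O)CCCC1=O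
F5 | step 6 | 6,6-dimethyl-1,4-dioxaspiro[4.5]decan-7-one | CC1(C)C(=O)CCCC12OCCO2
F6 | step 6 | 6,6,8-trimethyl-1,4-dioxaspiro[4.5]decan-7-one (racemic) | CC1CCC2(OCCO2)C(C)(C)C1=O
F7 | step 6 | 6,6,8-trimethyl-1,4-dioxaspiro[4.5]dec-7-en-7-yl trifluoromethanesulfonate | CC1=C(OS(=O)(=O)C(F)(F)F)C(C)(C)C2(CC1)OCCO2
F8 | step 6 | triisopropyl{[(2Z)-3-methyl-5-(6,6,8-trimethyl-1,4-dioxaspiro[4.5]dec-7-en-7-yl)pent-2-en-1-yl]oxy}silane | CC1=C(CC/C(C)=C\CO[Si](C(C)C)(C(C)C)C(C)C)C(C)(C)C2(CC1)OCCO2
F9 | step 8 | triisopropyl{[(2Z)-3-methyl-5-[2,6,6-trimethyl-5-(4,4,5,5-tetramethyl-1,3,2-dioxaborolan-2-yl)cyclohexa-1,4-dien-1-yl]pent-2-en-1-yl]oxy}silane | CC1=C(CC/C(C)=C\CO[Si](C(C)C)(C(C)C)C(C)C)C(C)(C)C(B2OC(C)(C)C(C)(C)O2)=CC1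
F10 | step 13 | {[(2R,6S,9S,10S)-4,10-dibromo-9-chloro-5,5,9-trimethyl-1-methylidenespiro[5.5]undec-3-en-2-yl]oxy}trimethylsilane | C=C1[C@H](O[Si](C)(C)C)C=C(Br)C(C)(C)[C@]12CC[C@](C)(Cl)[C@@H](Br)C2
A1 | alternative 1 | 3,3-dimethyl-2-methylidenecyclohexan-1-one | C=C1C(=O)CCCC1(C)C
A2 | alternative 1 | 5,5,9-trimethylspiro[5.5]undec-9-en-1-one (racemic) | O=C1CCCC(C)(C)C12CCC(C)=CC2
A3 | alternative 2 | (2R)-2-allyl-3,3-dimethyl-2-(3-methylbut-3-en-1-yl)cyclohexan-1-one | O=C1CCCC(C)(C)[C@]1(CC=C)CCC(C)=C
A4 | alternative 2 | (6R)-5,5,9-trimethylspiro[5.5]undec-9-en-1-one | O=C1CCCC(C)(C)[C@]12CCC(C)=CC2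
A5 | alternative 3 | (3E,5R)-4-bromo-6-[(3S,4S)-3-bromo-4-chloro-4-methylcyclohexylidene]-5-(tert-butyldimethylsilyloxy)-2-methyl-7-(trimethylsilyl)hept-3-en-2-ol (mixture of isomers at the exocyclic alkene) | C[Si](C)(C)CC(=C1CC[C@](C)(Cl)[C@@H](Br)C1)[C@H](O[Si](C)(C)C(C)(C)C)/C=C(/Br)C(C)(C)O
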